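Disconnections: first the flavanone C2–aryl bond, then the flavone pyranone (O1–C2 and C4–C4a, with C4 coming from CO), last flavone ring A at C8a–C8, C6–C7 and C4a–C8a.
Enabling feature: flavone ring A carries oxygens on C5, C7 and C8a in a 1,3,5 array with the aryl group on C6, and only the C8a oxygen (the later O1) has to be a free phenol, which is exactly the oxygen a cyclobutenone/alkoxyalkyne benzannulation delivers free.
Forward: an arylketene/ethoxyacetylene [2+2] adduct is isomerised through the 1,3-dione to the 2-aryl-3-ethoxycyclobutenone, and benzannulation with ethoxyacetylene then grows ring A around the existing aryl–C6 bond, so no biaryl coupling is needed.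
Ring C of the flavone is closed by iodination and carbonylative annulation with 4-ethynylanisole; the alkyl ethers are exchanged for benzyl and the bromide is turned into a boronic acid.
The flavanone is joined last: its chromanone ring arrives as 5,7-bis(benzyloxy)chromone, and the only stereocentre (2S) is set by ligand-controlled palladium-catalysed conjugate addition of the arylboronic acid; hydrogenolysis ends the route.

Key step: step 4

Remark: the target defines only C2, so the biaryl axis with its three ortho oxygens is treated as stereochemically undefined and is left uncontrolled; compounds 1, 2 (as a solution in hexanes), 14 and 21 are taken as catalogue chemicals.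

Step 1
Reactants: 1 2-(5-bromo-2-methoxyphenyl)acetic acid; 2 ethoxyacetylene
Product: 5 4-(5-bromo-2-methoxyphenyl)-3-ethoxycyclobut-2-en-1-one (racemic at C4), via acid chloride 3 (not isolated), via arylketene 4 (not isolated)
Conditions: (COCl)2, cat. DMF, CH2Cl2, 0 °C → rt, evaporate; then 2 (3 equiv), Et3N (1.2 equiv, slow addition), Et2O, 0 °C → rt
Reagents that add atoms: none
Why: Acid chloride formation and dehydrochlorination give the arylketene, which the electron-rich ynol ether should trap in a regioselective ketene–alkyne [2+2] cycloaddition (alkyne CH carbon to the ketene carbonyl carbon), the established entry to 3-ethoxycyclobutenones, with excess alkyne and slow base addition set against ketene dimerisation.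

Step 2
Reactants: 5 4-(5-bromo-2-methoxyphenyl)-3-ethoxycyclobut-2-en-1-one
Product: 6 2-(5-bromo-2-methoxyphenyl)-3-hydroxycyclobut-2-en-1-one (enol form of the 2-arylcyclobutane-1,3-dione)
Conditions: 1 M HCl, THF, rt
Reagents that add atoms: water, O
Why: Acid hydrolysis of the vinylogous ester (enol ether hydrolysis) should give the cyclobutane-1,3-dione, which rests as its aryl-conjugated enol, a strong vinylogous acid.

Step 3
Reactants: 6 2-(5-bromo-2-methoxyphenyl)-3-hydroxycyclobut-2-en-1-one
Product: 7 2-(5-bromo-2-methoxyphenyl)-3-ethoxycyclobut-2-en-1-one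
Conditions: Et3OBF4 (1.2 equiv), iPr2NEt, CH2Cl2, 0 °C → rt
Reagents that add atoms: triethyloxonium tetrafluoroborate, CC[O+](CC)CC.F[B-](F)(F)F
Why: O-Alkylation of the vinylogous carboxylate by a hard oxonium salt (oxonium esterification) should give the enol ether, and because the two carbonyl positions of the dione are equivalent only one product is possible, now with the aryl group on the alkene carbon C2.

Step 4
Reactants: 7 2-(5-bromo-2-methoxyphenyl)-3-ethoxycyclobut-2-en-1-one; 2 ethoxyacetylene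
Product: 12 4-(5-bromo-2-methoxyphenyl)-3,5-diethoxyphenol, via vinylketene 8 (not isolated), via vinylcyclobutenone 9 (not isolated), via dienylketene 10 (not isolated), via cyclohexadienone 11 (not isolated)
Conditions: 2 (3 equiv), toluene, sealed tube, 80 °C, then 110 °C
Reagents that add atoms: none
Why: Heating should open 7 by conrotatory 4π electrocyclic ring opening to aryl(1-ethoxyvinyl)ketene 8, whose carbonyl carbon is attacked by the nucleophilic CH terminus of ethoxyacetylene in a regiospecific [2+2] cycloaddition to give 4-vinylcyclobutenone 9; a second 4π opening gives dienylketene 10, which closes to dienone 11 and tautomerises to phenol 12. The closest known reaction type is the Danheiser benzannulation of cyclobutenones with alkoxy- or siloxyalkynes, which gives resorcinol monoethers with the alkyne oxygen meta and the cyclobutenone C2 substituent para to the new hydroxyl. The only ring closed, flavone ring A, arises by thermal 6π electrocyclisation of 10 (ketene carbon onto the CH2 terminus of the ethoxyvinyl group, the future C8a–C4a bond) after the [2+2] step has made the future C8a–C8 and C7–C6 bonds. No stereocentre is created (the quaternary carbon of 9 is lost again on ring opening), and the aryl–C6 bond is carried in on the ketene carbon. Two selectivities are required: the orientation of the [2+2] step, which the polarisation of the ynol ether secures and which places the two ethoxy groups on either side of the aryl group with the free hydroxyl para to it, and closure of 10 onto the vinyl terminus instead of the anisyl ring, which is secured because ring opening of 9 is reversible, closure onto the alkene costs no aromaticity and one ortho position of the aryl ring is blocked by OMe.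

Step 5
Reactants: 12 4-(5-bromo-2-methoxyphenyl)-3,5-diethoxyphenol
Product: 13 4-(5-bromo-2-methoxyphenyl)-3,5-diethoxy-2-iodophenol
Conditions: NIS (1.0 equiv), MeCN, −20 → 0 °C
Reagents that add atoms: N-iodosuccinimide, O=C1CCC(=O)N1I
Why: Electrophilic aromatic iodination should take place at one of the two equivalent positions ortho to the free hydroxyl of the phloroglucinol-type ring, one equivalent of reagent at low temperature being chosen to stop at the mono-iodide and to spare the deactivated bromoanisole ring.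

Step 6
Reactants: 13 4-(5-bromo-2-methoxyphenyl)-3,5-diethoxy-2-iodophenol; 14 1-ethynyl-4-methoxybenzene
Product: 16 6-(5-bromo-2-methoxyphenyl)-5,7-diethoxy-2-(4-methoxyphenyl)-4H-chromen-4-one, via alkynone 15 (not isolated)
Conditions: CO (1 atm), PdCl2(PPh3)2 (5 mol %), dppp (5 mol %), thiourea (5 mol %), Et2NH, 40–60 °C
Reagents that add atoms: carbon monoxide, [C-]#[O+]
Why: Carbonylative Sonogashira coupling (oxidative addition at C–I in preference to C–Br, CO insertion, alkynylation) should give the o-hydroxyaryl alkynone, which the secondary amine steers into 6-endo closure to the flavone, the known palladium-catalysed carbonylative annulation of o-iodophenols with terminal alkynes, and by the symmetry of 12 the aryl group can only end up on C6.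

Step 7
Reactants: 16 6-(5-bromo-2-methoxyphenyl)-5,7-diethoxy-2-(4-methoxyphenyl)-4H-chromen-4-one
Product: 17 6-(5-bromo-2-hydroxyphenyl)-5,7-dihydroxy-2-(4-hydroxyphenyl)-4H-chromen-4-one
Conditions: BBr3 (12 equiv), CH2Cl2, −78 °C → rt; then H2O
Reagents that add atoms: none
Why: Exhaustive Lewis-acid cleavage of the aryl ethyl and methyl ethers (BBr3 dealkylation) is routine on flavones and should leave the aryl bromide and the pyranone untouched.

Step 8
Reactants: 17 6-(5-bromo-2-hydroxyphenyl)-5,7-dihydroxy-2-(4-hydroxyphenyl)-4H-chromen-4-one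
Product: 18 5,7-bis(benzyloxy)-6-[2-(benzyloxy)-5-bromophenyl]-2-[4-(benzyloxy)phenyl]-4H-chromen-4-one
Conditions: BnBr (6 equiv), K2CO3, nBu4NI (cat.), DMF, 70 °C
Reagents that add atoms: benzyl bromide, BrCc1ccccc1
Why: Williamson etherification of all four phenols should install hydrogenolysable protection, the chelated and flanked 5-OH being the reason for excess reagent, iodide catalysis and heating.

Step 9
Reactants: 18 5,7-bis(benzyloxy)-6-[2-(benzyloxy)-5-bromophenyl]-2-[4-(benzyloxy)phenyl]-4H-chromen-4-one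
Product: 19 5,7-bis(benzyloxy)-6-[2-(benzyloxy)-5-(4,4,5,5-tetramethyl-1,3,2-dioxaborolan-2-yl)phenyl]-2-[4-(benzyloxy)phenyl]-4H-chromen-4-one
Conditions: B2pin2 (1.5 equiv), PdCl2(dppf) (5 mol %), KOAc, 1,4-dioxane, 90 °C
Reagents that add atoms: bis(pinacolato)diboron, CC1(C)OB(OC1(C)C)B1OC(C)(C)C(C)(C)O1
Why: Miyaura borylation by zerovalent palladium formed in situ should proceed readily at the aryl bromide, which has no ortho substituent, while the flavone and the benzyl ethers are inert.

Step 10
Reactants: 19 the pinacol boronate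
Product: 20 {4-(benzyloxy)-3-[5,7-bis(benzyloxy)-2-[4-(benzyloxy)phenyl]-4-oxo-4H-chromen-6-yl]phenyl}boronic acid
Conditions: NaIO4 (3 equiv), NH4OAc, acetone/THF/H2O, rt
Reagents that add atoms: water, O
Why: Periodate cleavage of the pinacol released in the hydrolysis equilibrium should drive the boronate to the free boronic acid under near-neutral conditions that the flavone tolerates (oxidative deprotection of pinacol boronates).

Step 11
Reactants: 21 2,4,6-trihydroxyacetophenone
Product: 22 1-[2,4-bis(benzyloxy)-6-hydroxyphenyl]ethan-1-one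
Conditions: BnBr (2.1 equiv), K2CO3, DMF, rt → 50 °C
Reagents that add atoms: benzyl bromide, BrCc1ccccc1
Why: Williamson etherification should stop at the dibenzyl ether because the remaining ortho hydroxyl is hydrogen-bonded to the acetyl group, as is usual for phloroacetophenone.

Step 12
Reactants: 22 1-[2,4-bis(benzyloxy)-6-hydroxyphenyl]ethan-1-one
Product: 24 5,7-bis(benzyloxy)-4H-chromen-4-one, via enaminone 23 (not isolated)
Conditions: Me2NCH(OMe)2, toluene, 100 °C; then conc. HCl, CH2Cl2, 40 °C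
Reagents that add atoms: N,N-dimethylformamide dimethyl acetal, COC(OC)N(C)C
Why: Condensation of the methyl ketone with the formamide acetal gives the enaminone, which under acid should close by intramolecular oxa-Michael addition and loss of dimethylamine (enaminone route to chromones).

Step 13
Reactants: 20 the arylboronic acid; 24 5,7-bis(benzyloxy)-4H-chromen-4-one
Product: 25 (2S)-5,7-bis(benzyloxy)-2-{4-(benzyloxy)-3-[5,7-bis(benzyloxy)-2-[4-(benzyloxy)phenyl]-4-oxo-4H-chromen-6-yl]phenyl}-2,3-dihydro-4H-chromen-4-one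
Conditions: 24 (2 equiv), Pd(OCOCF3)2 (10 mol %), (R)-4-tert-butyl-2-(pyridin-2-yl)-4,5-dihydrooxazole (12 mol %), NH4PF6 (30 mol %), H2O (5 equiv), ClCH2CH2Cl, 60 °C
Reagents that add atoms: none
Why: Palladium-catalysed asymmetric conjugate addition of an arylboronic acid to a chromone (transmetalation to the cationic divalent palladium–pyridinooxazoline complex, enantiodetermining insertion of the C2=C3 bond, protonolysis of the palladium enolate) should set C2 under ligand control, the (R) ligand being expected to deliver the aryl group to the Re face of C2 and so give 2S, a sense to be confirmed on chromone 24 with phenylboronic acid and answered with the antipodal ligand if it proves opposite.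

Step 14
Reactants: 25 the hexabenzyl ether
Product: 26 (2S)-5,7-dihydroxy-2-{4-hydroxy-3-[5,7-dihydroxy-2-(4-hydroxyphenyl)-4-oxo-4H-chromen-6-yl]phenyl}-2,3-dihydro-4H-chromen-4-one (CNP0277421.1)
Conditions: H2 (1 atm), 10% Pd/C, THF/MeOH, rt
Reagents that add atoms: none
Why: Hydrogenolysis of the six benzyl ethers over Pd/C is neutral, so C2 should not epimerise, and at atmospheric pressure it normally spares the flavone double bond, the chromanone carbonyl and the benzylic C2–O bond.

Compound list
1 | 2-(5-bromo-2-methoxyphenyl)acetic acid | OC(=O)Cc1cc(Br)ccc1OC | starting material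
2 | ethoxyacetylene (ethoxyethyne) | C#COCC | starting material
3 | 2-(5-bromo-2-methoxyphenyl)acetyl chloride | ClC(=O)Cc1cc(Br)ccc1OC | intermediate
4 | (5-bromo-2-methoxyphenyl)ketene | O=C=Cc1cc(Br)ccc1OC | intermediate
5 | 4-(5-bromo-2-methoxyphenyl)-3-ethoxycyclobut-2-en-1-one (racemic) | O=C1C=C(OCC)C1c1cc(Br)ccc1OC | intermediate
6 | 2-(5-bromo-2-methoxyphenyl)-3-hydroxycyclobut-2-en-1-one | O=C1CC(O)=C1c1cc(Br)ccc1OC | intermediate
7 | 2-(5-bromo-2-methoxyphenyl)-3-ethoxycyclobut-2-en-1-one | O=C1CC(OCC)=C1c1cc(Br)ccc1OC | intermediate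
8 | 2-(5-bromo-2-methoxyphenyl)-3-ethoxybuta-1,3-dien-1-one (vinylketene) | O=C=C(c1cc(Br)ccc1OC)C(OCC)=C | intermediate
9 | 4-(5-bromo-2-methoxyphenyl)-3-ethoxy-4-(1-ethoxyethenyl)cyclobut-2-en-1-one (racemic) | O=C1C=C(OCC)C1(c1cc(Br)ccc1OC)C(OCC)=C | intermediate
10 | (3E)-4-(5-bromo-2-methoxyphenyl)-3,5-diethoxyhexa-1,3,5-trien-1-one (dienylketene) | O=C=C/C(OCC)=C(c1cc(Br)ccc1OC)\C(OCC)=C | intermediate
11 | 4-(5-bromo-2-methoxyphenyl)-3,5-diethoxycyclohexa-2,4-dien-1-one | O=C1C=C(OCC)C(c2cc(Br)ccc2OC)=C(OCC)C1 | intermediate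
12 | 4-(5-bromo-2-methoxyphenyl)-3,5-diethoxyphenol | Oc1cc(OCC)c(-c2cc(Br)ccc2OC)c(OCC)c1 | intermediate
13 | 4-(5-bromo-2-methoxyphenyl)-3,5-diethoxy-2-iodophenol | Oc1cc(OCC)c(-c2cc(Br)ccc2OC)c(OCC)c1I | intermediate
14 | 1-ethynyl-4-methoxybenzene | C#Cc1ccc(OC)cc1 | starting material
15 | 1-[3-(5-bromo-2-methoxyphenyl)-2,4-diethoxy-6-hydroxyphenyl]-3-(4-methoxyphenyl)prop-2-yn-1-one | O=C(C#Cc1ccc(OC)cc1)c1c(O)cc(OCC)c(-c2cc(Br)ccc2OC)c1OCC | intermediate
16 | 6-(5-bromo-2-methoxyphenyl)-5,7-diethoxy-2-(4-methoxyphenyl)-4H-chromen-4-one | O=c1cc(-c2ccc(OC)cc2)oc2cc(OCC)c(-c3cc(Br)ccc3OC)c(OCC)c12 | intermediate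
17 | 6-(5-bromo-2-hydroxyphenyl)-5,7-dihydroxy-2-(4-hydroxyphenyl)-4H-chromen-4-one | O=c1cc(-c2ccc(O)cc2)oc2cc(O)c(-c3cc(Br)ccc3O)c(O)c12 | intermediate
18 | 5,7-bis(benzyloxy)-6-[2-(benzyloxy)-5-bromophenyl]-2-[4-(benzyloxy)phenyl]-4H-chromen-4-one | O=c1cc(-c2ccc(OCc3ccccc3)cc2)oc2cc(OCc3ccccc3)c(-c3cc(Br)ccc3OCc3ccccc3)c(OCc3ccccc3)c12 | intermediate
19 | 5,7-bis(benzyloxy)-6-[2-(benzyloxy)-5-(4,4,5,5-tetramethyl-1,3,2-dioxaborolan-2-yl)phenyl]-2-[4-(benzyloxy)phenyl]-4H-chromen-4-one | O=c1cc(-c2ccc(OCc3ccccc3)cc2)oc2cc(OCc3ccccc3)c(-c3cc(B4OC(C)(C)C(C)(C)O4)ccc3OCc3ccccc3)c(OCc3ccccc3)c12 | intermediate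
20 | {4-(benzyloxy)-3-[5,7-bis(benzyloxy)-2-[4-(benzyloxy)phenyl]-4-oxo-4H-chromen-6-yl]phenyl}boronic acid | O=c1cc(-c2ccc(OCc3ccccc3)cc2)oc2cc(OCc3ccccc3)c(-c3cc(B(O)O)ccc3OCc3ccccc3)c(OCc3ccccc3)c12 | intermediate
21 | 2,4,6-trihydroxyacetophenone | CC(=O)c1c(O)cc(O)cc1O | starting material
22 | 1-[2,4-bis(benzyloxy)-6-hydroxyphenyl]ethan-1-one | CC(=O)c1c(O)cc(OCc2ccccc2)cc1OCc1ccccc1 | intermediate
23 | (E)-1-[2,4-bis(benzyloxy)-6-hydroxyphenyl]-3-(dimethylamino)prop-2-en-1-one | CN(C)/C=C/C(=O)c1c(O)cc(OCc2ccccc2)cc1OCc1ccccc1 | intermediate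
24 | 5,7-bis(benzyloxy)-4H-chromen-4-one | O=c1ccoc2cc(OCc3ccccc3)cc(OCc3ccccc3)c12 | intermediate
25 | (2S)-5,7-bis(benzyloxy)-2-{4-(benzyloxy)-3-[5,7-bis(benzyloxy)-2-[4-(benzyloxy)phenyl]-4-oxo-4H-chromen-6-yl]phenyl}-2,3-dihydro-4H-chromen-4-one | O=C1C[C@@H](c2ccc(OCc3ccccc3)c(-c3c(OCc4ccccc4)cc4oc(-c5ccc(OCc6ccccc6)cc5)cc(=O)c4c3OCc3ccccc3)c2)Oc2cc(OCc3ccccc3)cc(OCc3ccccc3)c21 | intermediate
26 | (2S)-5,7-dihydroxy-2-{4-hydroxy-3-[5,7-dihydroxy-2-(4-hydroxyphenyl)-4-oxo-4H-chromen-6-yl]phenyl}-2,3-dihydro-4H-chromen-4-one | O=C1C[C@@H](c2ccc(O)c(-c3c(O)cc4oc(-c5ccc(O)cc5)cc(=O)c4c3O)c2)Oc2cc(O)cc(O)c21 | target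

Total step count: 14. Longest linear sequence: 12 steps (steps 1 to 10, 13 and 14, from acid 1); steps 11 and 12 make the chromone in a side branch.

Steps most likely to fail

Step 4. The hindered aryl(ethoxyvinyl)ketene may dimerise or be intercepted before the [2+2] union at the carbon that becomes quaternary. The ynol ether may also decompose thermally before it is consumed, the dienylketene may close onto the anisyl ring to a naphthol, and the ketene may acylate the product phenol. The fallback gives up the benzannulation and makes the aryl–C6 bond by cross-coupling on a preformed flavone; it sets out from 21 and comes back at 17. C-Aroylation of the lithium polyanion of 21 (LiN(SiMe3)2, THF, −78 °C → rt, 4-methoxybenzoyl chloride; Baker–Venkataraman-type) should give 1-(4-methoxyphenyl)-3-(2,4,6-trihydroxyphenyl)propane-1,3-dione F1. Cyclodehydration (H2SO4, AcOH, 95 °C) gives 5,7-dihydroxy-2-(4-methoxyphenyl)-4H-chromen-4-one F2. Selective methylation of the unchelated 7-OH (MeI, K2CO3, acetone) gives 5-hydroxy-7-methoxy-2-(4-methoxyphenyl)-4H-chromen-4-one F3. Iodination directed by the free 5-OH (I2, TlOAc, CH2Cl2) should give 5-hydroxy-6-iodo-7-methoxy-2-(4-methoxyphenyl)-4H-chromen-4-one F4. Suzuki–Miyaura coupling with (5-bromo-2-methoxyphenyl)boronic acid (Pd(PPh3)4, Na2CO3, DME/H2O, 80 °C, the iodide reacting ahead of the bromide) gives 6-(5-bromo-2-methoxyphenyl)-5-hydroxy-7-methoxy-2-(4-methoxyphenyl)-4H-chromen-4-one F5. BBr3 in CH2Cl2 then gives 17, and the route continues with step 8.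

Step 13. Insertion into the electron-rich dialkoxychromone may be slow, so that protodeboronation of the valuable and poorly soluble boronic acid wins, or the facial selectivity may be insufficient. The fallback builds the flavanone through a chalcone and takes the configuration from a separation; it sets out from 18 and comes back at 25. Reductive carbonylation of the bromide (Pd(OAc)2, di(1-adamantyl)-n-butylphosphine, CO/H2 5 bar, TMEDA, toluene, 100 °C) should give 4-(benzyloxy)-3-{5,7-bis(benzyloxy)-2-[4-(benzyloxy)phenyl]-4-oxo-4H-chromen-6-yl}benzaldehyde F6. Claisen–Schmidt condensation with 22 (KOH, EtOH/THF, rt) gives (E)-1-[2,4-bis(benzyloxy)-6-hydroxyphenyl]-3-{4-(benzyloxy)-3-[5,7-bis(benzyloxy)-2-[4-(benzyloxy)phenyl]-4-oxo-4H-chromen-6-yl]phenyl}prop-2-en-1-one F7. Oxa-Michael cyclisation (NaOAc, EtOH/THF, reflux) gives racemic 5,7-bis(benzyloxy)-2-{4-(benzyloxy)-3-[5,7-bis(benzyloxy)-2-[4-(benzyloxy)phenyl]-4-oxo-4H-chromen-6-yl]phenyl}-2,3-dihydro-4H-chromen-4-one F8. Preparative HPLC on a chiral stationary phase separates 25 from the (2R)-enantiomer of 25 F9, which can be returned to F8 by base-mediated ring opening and reclosure. The route continues from 25 with step 14.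

Step 6. Oxidative addition and CO insertion at the doubly flanked, electron-rich C–I bond may be slow, leaving room for non-carbonylative coupling, 5-exo closure to the aurone or erosion of the C–Br bond. The fallback builds the pyranone by classical carbonyl chemistry without palladium; it sets out from 12 (step 5 is then not needed) and comes back at 16. Fries-type C-acetylation ortho to the hydroxyl (Ac2O, BF3·OEt2, 70 °C) should give 1-[3-(5-bromo-2-methoxyphenyl)-2,4-diethoxy-6-hydroxyphenyl]ethan-1-one F10. Claisen–Schmidt condensation with 4-methoxybenzaldehyde (KOH, EtOH, rt) gives (E)-1-[3-(5-bromo-2-methoxyphenyl)-2,4-diethoxy-6-hydroxyphenyl]-3-(4-methoxyphenyl)prop-2-en-1-one F11. Oxidative cyclisation (cat. I2, DMSO, 130 °C) then gives 16, and the route continues with step 7.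

Further compounds
F1 | step 4 | 1-(4-methoxyphenyl)-3-(2,4,6-trihydroxyphenyl)propane-1,3-dione | O=C(CC(=O)c1c(O)cc(O)cc1O)c1ccc(OC)cc1
F2 | step 4 | 5,7-dihydroxy-2-(4-methoxyphenyl)-4H-chromen-4-one | O=c1cc(-c2ccc(OC)cc2)oc2cc(O)cc(O)c12
F3 | step 4 | 5-hydroxy-7-methoxy-2-(4-methoxyphenyl)-4H-chromen-4-one | O=c1cc(-c2ccc(OC)cc2)oc2cc(OC)cc(O)c12
F4 | step 4 | 5-hydroxy-6-iodo-7-methoxy-2-(4-methoxyphenyl)-4H-chromen-4-one | O=c1cc(-c2ccc(OC)cc2)oc2cc(OC)c(I)c(O)c12
F5 | step 4 | 6-(5-bromo-2-methoxyphenyl)-5-hydroxy-7-methoxy-2-(4-methoxyphenyl)-4H-chromen-4-one | O=c1cc(-c2ccc(OC)cc2)oc2cc(OC)c(-c3cc(Br)ccc3OC)c(O)c12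
F6 | step 13 | 4-(benzyloxy)-3-{5,7-bis(benzyloxy)-2-[4-(benzyloxy)phenyl]-4-oxo-4H-chromen-6-yl}benzaldehyde | O=Cc1ccc(OCc2ccccc2)c(-c2c(OCc3ccccc3)cc3oc(-c4ccc(OCc5ccccc5)cc4)cc(=O)c3c2OCc2ccccc2)c1
F7 | step 13 | (E)-1-[2,4-bis(benzyloxy)-6-hydroxyphenyl]-3-{4-(benzyloxy)-3-[5,7-bis(benzyloxy)-2-[4-(benzyloxy)phenyl]-4-oxo-4H-chromen-6-yl]phenyl}prop-2-en-1-one | O=C(/C=C/c1ccc(OCc2ccccc2)c(-c2c(OCc3ccccc3)cc3oc(-c4ccc(OCc5ccccc5)cc4)cc(=O)c3c2OCc2ccccc2)c1)c1c(O)cc(OCc2ccccc2)cc1OCc1ccccc1
F8 | step 13 | racemic 5,7-bis(benzyloxy)-2-{4-(benzyloxy)-3-[5,7-bis(benzyloxy)-2-[4-(benzyloxy)phenyl]-4-oxo-4H-chromen-6-yl]phenyl}-2,3-dihydro-4H-chromen-4-one | O=C1CC(c2ccc(OCc3ccccc3)c(-c3c(OCc4ccccc4)cc4oc(-c5ccc(OCc6ccccc6)cc5)cc(=O)c4c3OCc3ccccc3)c2)Oc2cc(OCc3ccccc3)cc(OCc3ccccc3)c21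
F9 | step 13 | (2R)-5,7-bis(benzyloxy)-2-{4-(benzyloxy)-3-[5,7-bis(benzyloxy)-2-[4-(benzyloxy)phenyl]-4-oxo-4H-chromen-6-yl]phenyl}-2,3-dihydro-4H-chromen-4-one | O=C1C[C@H](c2ccc(OCc3ccccc3)c(-c3c(OCc4ccccc4)cc4oc(-c5ccc(OCc6ccccc6)cc5)cc(=O)c4c3OCc3ccccc3)c2)Oc2cc(OCc3ccccc3)cc(OCc3ccccc3)c21
F10 | step 6 | 1-[3-(5-bromo-2-methoxyphenyl)-2,4-diethoxy-6-hydroxyphenyl]ethan-1-one | CC(=O)c1c(O)cc(OCC)c(-c2cc(Br)ccc2OC)c1OCC
F11 | step 6 | (E)-1-[3-(5-bromo-2-methoxyphenyl)-2,4-diethoxy-6-hydroxyphenyl]-3-(4-methoxyphenyl)prop-2-en-1-one | O=C(/C=C/c1ccc(OC)cc1)c1c(O)cc(OCC)c(-c2cc(Br)ccc2OC)c1OCC
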